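**Retrosynthetic overview**
- Ring numbering: C1 (CH2SO2CH3), C2 (Br), C3 (OH), C4 (OH), C5 (Br), C6 (Br). The plan rests on the C3–C4 bond between the two hydroxylated ring carbons, and on C2–C1–C6–C5 being a plain four-carbon chain that carries only the C1 side chain.
- The three C–Br bonds and the aromaticity are installed last, by bromine acting on 4-(methylsulfonylmethyl)cyclohexane-1,2-dione.
- The dione is traced back through its two regioisomeric 2-hydroxycyclohexanones, which are opened at C3–C4 to 3-(methylsulfonylmethyl)hexanedial. In the forward sense this is a carbene-catalysed acyloin closure, the only ring-forming event, with the ketols oxidized in the same flask.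
- The dialdehyde comes from the corresponding diester, assembled by Michael addition of methyl 2-(methylsulfonyl)acetate to dimethyl (E)-hex-2-enedioate and Krapcho removal of the extra ester.

Key step: step 5

Remark: the target is achiral. The stereocenters created in steps 1 and 5 are uncontrolled and are all destroyed by step 6, so racemates and diastereomer mixtures are carried on unseparated. Diester 1 is taken as a catalogue compound.

**Step 1**
Reactants: 1 dimethyl (E)-hex-2-enedioate; 2 methyl 2-(methylsulfonyl)acetate
Product: 3 dimethyl 3-[2-methoxy-1-(methylsulfonyl)-2-oxoethyl]hexanedioate (racemic mixture of diastereomers)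
Conditions: 2 (1.2 equiv), DBU (0.5 equiv), MeCN, 60 °C
Reagents that add atoms: none
Why: Michael addition, in which the carbanion of 2 (stabilized by sulfone and ester) adds to the β-carbon of the enoate and the adduct enolate is protonated by further 2; the two new stereocenters form without control, one being removed in step 2 and the other erased on aromatization.

**Step 2**
Reactants: 3 dimethyl 3-[2-methoxy-1-(methylsulfonyl)-2-oxoethyl]hexanedioate
Product: 4 dimethyl 3-(methylsulfonylmethyl)hexanedioate (racemic)
Conditions: LiCl (2 equiv), H2O (2 equiv), DMSO, 150 °C
Reagents that add atoms: none
Why: Krapcho dealkoxycarbonylation, in which chloride demethylates the ester geminal to the sulfone because only there does loss of CO2 leave a sulfonyl-stabilized carbanion for water to protonate, so the two unactivated methyl esters should persist.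

**Step 3**
Reactants: 4 dimethyl 3-(methylsulfonylmethyl)hexanedioate
Product: 5 3-(methylsulfonylmethyl)hexane-1,6-diol (racemic)
Conditions: LiBH4 (2.5 equiv), THF, 0 to 50 °C; aq. NH4Cl
Reagents that add atoms: none
Why: Hydride reduction of both esters to primary alcohols by LiBH4, a reagent to which the dialkyl sulfone is inert.

**Step 4**
Reactants: 5 3-(methylsulfonylmethyl)hexane-1,6-diol
Product: 6 3-(methylsulfonylmethyl)hexanedial (racemic, used crude at once)
Conditions: (COCl)2 (2.6 equiv), DMSO (5.5 equiv), CH2Cl2, −78 °C; Et3N (8 equiv), −78 to 0 °C
Reagents that add atoms: none
Why: Swern oxidation of both primary alcohols stops cleanly at the aldehyde level, and the low temperature and short contact with Et3N should keep the enolizable dialdehyde from self-condensing.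

**Step 5**
Reactants: 6 3-(methylsulfonylmethyl)hexanedial
Product: 9 4-(methylsulfonylmethyl)cyclohexane-1,2-dione (racemic), via 2-hydroxy-5-(methylsulfonylmethyl)cyclohexan-1-one 7 (not isolated), via 2-hydroxy-4-(methylsulfonylmethyl)cyclohexan-1-one 8 (not isolated)
Conditions: 3-benzyl-5-(2-hydroxyethyl)-4-methylthiazolium chloride (15 mol%), Et3N (0.5 equiv), EtOH, 78 °C, N2, slow addition of 6 (final 0.02 M); then concentrate, AcOH/H2O, Cu(OAc)2·H2O (2.2 equiv), 60 °C
Reagents that add atoms: none
Why: Intramolecular benzoin (acyloin) reaction under thiazol-2-ylidene catalysis: Et3N deprotonates the thiazolium salt, the carbene adds to one formyl group, proton transfer gives an enaminol that acts as an acyl anion equivalent, and this carbon attacks the second formyl carbon before the carbene is released. The closest known reaction type is the thiazolium-catalysed cyclization of aliphatic 1,5- and 1,6-dialdehydes to 2-hydroxycyclopentanones and 2-hydroxycyclohexanones. The one ring closes in the 6-exo-trig mode, and the two carbons joined become C3 and C4 of the later arene. The single new stereocenter, the carbinol carbon, is set without control by the achiral catalyst, and which formyl group ends up as the ketone is likewise open, so ketols 7 and 8 should both form as cis/trans mixtures. The selectivity needed is acyloin closure over the five-ring intramolecular aldol condensation and over intermolecular coupling; it is secured by a weak amine base that barely enolizes the aldehydes, by fast carbene addition to two unhindered formyl groups held in a 1,6-relationship, and by high dilution, while the sulfone offers no electrophilic site. Acidification then stops the reversible carbene chemistry, and divalent copper oxidizes each α-hydroxy ketone through its enediol to the 1,2-diketone while being reduced to monovalent copper, so that all regio- and stereoisomers converge on the single dione 9 and isolation of the dimerization-prone ketol mixture is avoided.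

**Step 6**
Reactants: 9 4-(methylsulfonylmethyl)cyclohexane-1,2-dione
Product: 11 3,4,6-tribromo-5-(methylsulfonylmethyl)benzene-1,2-diol, via 4-(methylsulfonylmethyl)benzene-1,2-diol 10 (not isolated)
Conditions: Br2 (4.5 equiv), AcOH, 20 to 60 °C, dark; aq. NaHSO3 work-up
Reagents that add atoms: bromine, BrBr
Why: Bromination–dehydrobromination aromatization of a cyclohexane-1,2-dione (α-bromination of the enol, loss of HBr, tautomerization) should give the catechol, and electrophilic aromatic bromination then fills the three free positions, each ortho or para to a hydroxyl; the last stereocenter disappears, and the reductive work-up returns any ortho-quinone to the catechol.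

**Compound list**
1 | dimethyl (E)-hex-2-enedioate | COC(=O)/C=C/CCC(=O)OC | starting material
2 | methyl 2-(methylsulfonyl)acetate | COC(=O)CS(C)(=O)=O | starting material
3 | dimethyl 3-[2-methoxy-1-(methylsulfonyl)-2-oxoethyl]hexanedioate (racemic diastereomer mixture) | COC(=O)CC(CCC(=O)OC)C(C(=O)OC)S(C)(=O)=O | intermediate
4 | dimethyl 3-(methylsulfonylmethyl)hexanedioate (racemic) | COC(=O)CC(CCC(=O)OC)CS(C)(=O)=O | intermediate
5 | 3-(methylsulfonylmethyl)hexane-1,6-diol (racemic) | OCCC(CCCO)CS(C)(=O)=O | intermediate
6 | 3-(methylsulfonylmethyl)hexanedial (racemic) | CS(=O)(=O)CC(CC=O)CCC=O | intermediate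
7 | 2-hydroxy-5-(methylsulfonylmethyl)cyclohexan-1-one (stereoisomer mixture, not isolated) | CS(=O)(=O)CC1CCC(O)C(=O)C1 | intermediate
8 | 2-hydroxy-4-(methylsulfonylmethyl)cyclohexan-1-one (stereoisomer mixture, not isolated) | CS(=O)(=O)CC1CCC(=O)C(O)C1 | intermediate
9 | 4-(methylsulfonylmethyl)cyclohexane-1,2-dione (racemic) | CS(=O)(=O)CC1CCC(=O)C(=O)C1 | intermediate
10 | 4-(methylsulfonylmethyl)benzene-1,2-diol (not isolated) | CS(=O)(=O)Cc1ccc(O)c(O)c1 | intermediate
11 | 3,4,6-tribromo-5-(methylsulfonylmethyl)benzene-1,2-diol | CS(=O)(=O)Cc1c(Br)c(O)c(O)c(Br)c1Br | target

**Step count**
Total steps: 6. Longest linear sequence: 6.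

**Steps most likely to fail**

Step 5. The carbene-mediated closure may be outrun by amine-promoted intramolecular aldol cyclodehydration of the dialdehyde to five-membered enals, or by intermolecular acyloin oligomerization. The fallback joins the same two carbons reductively instead of by polarity reversal. It sets out from dialdehyde 6: SmI2 (2.5 equiv) in THF/t-BuOH at −78 °C should effect intramolecular pinacol coupling to 4-(methylsulfonylmethyl)cyclohexane-1,2-diol F1, as a stereoisomer mixture, the dialkyl sulfone being inert to SmI2 without strongly donating additives. Double oxidation of this vicinal diol with DMSO/trifluoroacetic anhydride and Et3N at −60 °C, which does not cleave the C–C bond, would then give the dione. The fallback comes back to the route at compound 9.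

Step 6. Running dehydrogenation and threefold bromination in one flask may lead to over-bromination to non-aromatic bromodienones, oxidation of the catechol to the ortho-quinone, or incomplete loss of HBr. The fallback separates the two events. It sets out from dione 9: catalytic I2 in DMSO at 80–100 °C (α-iodination, loss of HI, tautomerization, DMSO as terminal oxidant) should aromatize it without introducing halogen, and the catechol 10 is then isolated. A measured 3.05 equiv of Br2 in AcOH/CH2Cl2 at 0 °C would brominate the three free positions under stoichiometric control. The fallback comes back at target 11.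

Step 1. Conjugate addition to a β-alkyl enoate is slow and reversible, and DBU may deconjugate the acceptor or promote retro-addition before the adduct accumulates. The fallback exchanges donor and acceptor roles. It sets out from sulfonyl ester 2: Knoevenagel condensation with commercial methyl 4-oxobutanoate (piperidine/AcOH, toluene, water removal) should give dimethyl 2-(methylsulfonyl)hex-2-enedioate F2, as an alkene isomer mixture, a doubly activated acceptor. A Mukaiyama–Michael addition of 1-methoxy-1-(trimethylsilyloxy)ethene (TiCl4, CH2Cl2, −78 °C, aqueous work-up) would then deliver the CH2CO2CH3 group to its β-carbon. The fallback comes back at triester 3.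

**Further compounds**
F1 | step 5 | 4-(methylsulfonylmethyl)cyclohexane-1,2-diol | CS(=O)(=O)CC1CCC(O)C(O)C1
F0 | step 6 | none | none
F2 | step 1 | dimethyl 2-(methylsulfonyl)hex-2-enedioate | COC(=O)CCC=C(C(=O)OC)S(C)(=O)=O
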